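**Plan**

1. Target locants as a chroman-4-one (O1, C2, C3, C4, C4a, C5–C8, C8a). The retrosynthesis cuts the O1–C2 bond of the dihydropyranone (ring C) first, then C8–prenyl, C8–CH2 of the lavandulyl group, the benzylic C–Ph bond, the acyl C4–C4a bond and the C2–C3 aldol bond. The carboxyl group is held as a temporary δ-lactone on O5.
2. Forward: tris-MOM phloroglucinol (ring A) is acylated with an aldol-derived Weinreb amide. The single free ortho-OH then carries a propiolate that is closed to a coumarin (temporary lactone ring). Phenyl (Rh), lavandulyl (Negishi) and, after MOM removal, prenyl (palladium, dearomatising) are added. Ring C is closed last and the lactone is opened.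
3. Enabling feature: in the dearomatised precursor the enol oxygen on C8a belongs to a vinylogous acid running C8a=C4a–C5=C6–C7=O and lies 1,5 to the carbinol carbon of the C4a acyl chain. The lactone fused at C5–C6 ties up O5 and the carboxyl group, so only O1–C2 can form.
4. Stereochemistry: C2 and C3 come from an Evans syn-aldol, with C2 inverted in the ring closure. The benzylic centre comes from Rh/(S)-SEGPHOS conjugate arylation, the lavandulyl centre from an Evans deconjugative alkylation, and quaternary C8 from ligand control in the dearomative prenylation.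

Key step: step 18

Remark: the dearomatised intermediates 31 and 32 are drawn as the 5-oxo/7-enol tautomers (chromen-2-one locants) that correspond to the tautomer in which the target is written.

**Route**

Step 1
Reactants: 1 (R)-4-benzyl-3-propanoyl-1,3-oxazolidin-2-one; 2 acetaldehyde
Product: 4 (4R)-4-benzyl-3-[(2R,3S)-3-hydroxy-2-methylbutanoyl]-1,3-oxazolidin-2-one, via dibutylboron Z-enolate 3 (not isolated)
Conditions: n-Bu2BOTf, Et3N, CH2Cl2, −78 to 0 °C; then 2, −78 to 0 °C; pH 7 buffer, MeOH, H2O2
Reagents that add atoms: none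
Why: Evans syn-aldol reaction, in which the Z-boron enolate reacts through a Zimmerman–Traxler chair on the face away from the auxiliary benzyl group and should set the side-chain centres as 2R,3S.

Step 2
Reactants: 4
Product: 5 (2R,3S)-3-hydroxy-N-methoxy-N,2-dimethylbutanamide
Conditions: MeNH(OMe)·HCl, AlMe3, CH2Cl2, −20 to 0 °C; 0.5 M HCl work-up
Reagents that add atoms: N,O-dimethylhydroxylamine hydrochloride, CNOC.Cl
Why: Weinreb transamidation of an aldol imide, in which the aluminium amide attacks the exocyclic carbonyl with help from the free β-hydroxyl and leaves both stereocentres untouched.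

Step 3
Reactants: 5
Product: 6 (2R,3S)-N-methoxy-3-(methoxymethoxy)-N,2-dimethylbutanamide
Conditions: MOMCl, i-Pr2NEt, CH2Cl2, 0 °C to rt
Reagents that add atoms: chloromethyl methyl ether, COCCl
Why: MOM protection (O-alkylation), so that the carbinol survives the aryllithium and is later unveiled together with the phenols.

Step 4
Reactants: 7 phloroglucinol
Product: 8 1,3,5-tris(methoxymethoxy)benzene
Conditions: NaH, MOMCl, DMF, 0 °C to rt
Reagents that add atoms: chloromethyl methyl ether, COCCl
Why: threefold Williamson O-alkylation of the phenoxides, giving ether groups that later direct lithiation.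

Step 5
Reactants: 8 1,3,5-tris(methoxymethoxy)benzene; 6 (2R,3S)-N-methoxy-3-(methoxymethoxy)-N,2-dimethylbutanamide
Product: 10 (2R,3S)-3-(methoxymethoxy)-2-methyl-1-[2,4,6-tris(methoxymethoxy)phenyl]butan-1-one, via 2,4,6-tris(methoxymethoxy)phenyllithium 9 (not isolated)
Conditions: n-BuLi, THF, 0 °C; then 6, −78 to −20 °C; aq. NH4Cl
Reagents that add atoms: none
Why: directed ortho-lithiation between two OMOM groups (all three ring positions are equivalent) followed by Weinreb ketone synthesis, where the lithium chelate prevents over-addition.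

Step 6
Reactants: 10
Product: 11 (2R,3S)-1-[2-hydroxy-4,6-bis(methoxymethoxy)phenyl]-3-(methoxymethoxy)-2-methylbutan-1-one
Conditions: I2 (10 mol %), MeOH, rt
Reagents that add atoms: none
Why: carbonyl-assisted acetal cleavage, in which one of the two equivalent MOM groups ortho to the ketone should leave first because the freed phenol hydrogen-bonds to the carbonyl, which then slows the second cleavage.

Step 7
Reactants: 11; 12 propiolic acid
Product: 13 3,5-bis(methoxymethoxy)-2-[(2R,3S)-3-(methoxymethoxy)-2-methylbutanoyl]phenyl prop-2-ynoate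
Conditions: DCC, DMAP (cat.), CH2Cl2, −20 to 0 °C
Reagents that add atoms: none
Why: Steglich esterification of the only free phenol, which fixes the oxygen that will carry the lactone.

Step 8
Reactants: 13
Product: 14 5,7-bis(methoxymethoxy)-8-[(2R,3S)-3-(methoxymethoxy)-2-methylbutanoyl]-2H-chromen-2-one
Conditions: Ph3PAuCl (5 mol %), AgOTf (5 mol %), 1,2-dichloroethane, rt to 50 °C
Reagents that add atoms: none
Why: gold-catalysed intramolecular alkyne hydroarylation (6-endo-dig) of an aryl propiolate, in which the single free ortho carbon, activated by one ortho and one para OMOM group, attacks the gold-bound alkyne.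

Step 9
Reactants: 14; 15 phenylboronic acid
Product: 16 (4S)-5,7-bis(methoxymethoxy)-8-[(2R,3S)-3-(methoxymethoxy)-2-methylbutanoyl]-4-phenylchroman-2-one
Conditions: Rh(acac)(C2H4)2 (3 mol %), (S)-SEGPHOS (3.3 mol %), 1,4-dioxane/H2O 10:1, 60 °C
Reagents that add atoms: none
Why: rhodium-catalysed asymmetric 1,4-addition of an arylboronic acid to a coumarin (Hayashi–Miyaura reaction), in which the (S)-bisphosphine should direct phenyl to one face of C4 and set the benzylic centre as S.

Step 10
Reactants: 16
Product: 17 (4S)-6-iodo-5,7-bis(methoxymethoxy)-8-[(2R,3S)-3-(methoxymethoxy)-2-methylbutanoyl]-4-phenylchroman-2-one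
Conditions: N-iodosuccinimide, MeCN, 0 °C, dark
Reagents that add atoms: N-iodosuccinimide, O=C1CCC(=O)N1I
Why: electrophilic aromatic iodination at C6, the only unsubstituted position of the trioxygenated ring.

Step 11
Reactants: 18 (S)-4-benzyl-1,3-oxazolidin-2-one; 19 3-methylbut-2-enoyl chloride
Product: 21 (4S)-4-benzyl-3-(3-methylbut-2-enoyl)-1,3-oxazolidin-2-one, via lithium oxazolidinide 20 (not isolated)
Conditions: n-BuLi, THF, −78 °C; then 19, −78 to 0 °C
Reagents that add atoms: none
Why: N-acylation of the lithiated Evans auxiliary by an acid chloride.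

Step 12
Reactants: 21; 22 1-bromo-3-methylbut-2-ene (prenyl bromide)
Product: 24 (4S)-4-benzyl-3-[(2S)-5-methyl-2-(prop-1-en-2-yl)hex-4-enoyl]-1,3-oxazolidin-2-one, via sodium dienolate 23 (not isolated)
Conditions: NaN(SiMe3)2, THF, −78 °C; then 22, −78 to −40 °C
Reagents that add atoms: none
Why: Evans deconjugative α-alkylation, in which γ-deprotonation gives the chelated Z-dienolate and prenyl bromide should enter at the α-carbon on the face away from the benzyl group, setting the lavandulyl centre.

Step 13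
Reactants: 24
Product: 25 (S)-lavandulol, (2S)-5-methyl-2-(prop-1-en-2-yl)hex-4-en-1-ol
Conditions: LiBH4, MeOH (1 equiv), Et2O, 0 °C; aq. NH4Cl
Reagents that add atoms: none
Why: reductive cleavage of the N-acyl oxazolidinone at the exocyclic carbonyl, which does not touch the β,γ-alkene or the stereocentre.

Step 14
Reactants: 25
Product: 26 (S)-lavandulyl iodide, (3S)-3-(iodomethyl)-2,6-dimethylhepta-1,5-diene
Conditions: I2, PPh3, imidazole, CH2Cl2, 0 °C
Reagents that add atoms: iodine, II
Why: Appel-type iodination by substitution at the primary CH2, which leaves the neighbouring stereocentre alone.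

Step 15
Reactants: 26 (S)-lavandulyl iodide; 17 (4S)-6-iodo-5,7-bis(methoxymethoxy)-8-[(2R,3S)-3-(methoxymethoxy)-2-methylbutanoyl]-4-phenylchroman-2-one
Product: 28 (4S)-5,7-bis(methoxymethoxy)-8-[(2R,3S)-3-(methoxymethoxy)-2-methylbutanoyl]-6-[(2R)-5-methyl-2-(prop-1-en-2-yl)hex-4-en-1-yl]-4-phenylchroman-2-one, via (S)-lavandulylzinc iodide 27 (not isolated)
Conditions: Zn dust, LiCl, THF, 40 °C; then 17, Pd(OAc)2 (3 mol %), SPhos (6 mol %), THF/NMP, rt to 45 °C
Reagents that add atoms: none
Why: Negishi sp3–sp2 cross-coupling, in which the bulky biarylphosphine should let reductive elimination at the hindered, electron-rich aryl outrun β-hydride elimination, while ketone, lactone and MOM ethers tolerate the organozinc.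

Step 16
Reactants: 28
Product: 29 (4S)-5,7-dihydroxy-8-[(2R,3S)-3-hydroxy-2-methylbutanoyl]-6-[(2R)-5-methyl-2-(prop-1-en-2-yl)hex-4-en-1-yl]-4-phenylchroman-2-one
Conditions: ZnBr2, n-PrSH, CH2Cl2, 0 °C, short reaction time
Reagents that add atoms: none
Why: Lewis acid–thiol cleavage of all three MOM acetals under non-aqueous conditions, chosen so that the lactone is not hydrolysed (and so cannot re-close on the 5-OH) and the lavandulyl alkenes are not protonated.

Step 17
Reactants: 29; 30 3-methylbut-2-en-1-yl acetate (prenyl acetate)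
Product: 31 (4S,6S)-7-hydroxy-8-[(2R,3S)-3-hydroxy-2-methylbutanoyl]-6-(3-methylbut-2-en-1-yl)-6-[(2R)-5-methyl-2-(prop-1-en-2-yl)hex-4-en-1-yl]-4-phenyl-3,4-dihydro-2H-chromene-2,5(6H)-dione
Conditions: Pd2(dba)3·CHCl3 (2.5 mol %), trans-N,N'-bis[2-(diphenylphosphino)benzoyl]cyclohexane-1,2-diamine (7.5 mol %, the antipode that gives 6S), K2CO3, 1,4-dioxane, rt; aq. NaH2PO4 work-up
Reagents that add atoms: none
Why: Proposed new method: ionisation of prenyl acetate by the zerovalent palladium–bisphosphine complex gives a cationic η3-(1,1-dimethylallyl)palladium, which the potassium phenoxide of 29 should attack from outside the metal at the unsubstituted allyl terminus through C6, its most electron-rich carbon (flanked by both phenoxide oxygens, whereas C8 carries the acyl group and C4a the lactone arm); the dearomatised product is a stabilised vinylogous acid, any O-prenyl ether re-ionises and funnels to carbon, and the chiral pocket rather than the remote centres should choose the face of the flat phenoxide and set quaternary C6 as S; the closest known reaction types are the palladium-catalysed asymmetric allylic dearomatisation of 1-substituted 2-naphthols with this ligand class and the palladium-catalysed C-allylation of phloroglucinols.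

Step 18
Reactants: 31
Product: 32 (4S,6S,8R,9R)-8,9-dimethyl-6-(3-methylbut-2-en-1-yl)-6-[(2R)-5-methyl-2-(prop-1-en-2-yl)hex-4-en-1-yl]-4-phenyl-3,4,8,9-tetrahydro-2H-pyrano[2,3-f]chromene-2,5,10(6H)-trione
Conditions: PPh3, DIAD (slow addition), toluene/THF, −20 to 0 °C
Reagents that add atoms: none
Why: Under Mitsunobu conditions the PPh3–DIAD betaine is protonated by the vinylogous acid of ring A (the C7 enol, about as acidic as a carboxylic acid) and turns the side-chain hydroxyl into an alkoxyphosphonium ion, which the C7 enolate oxygen displaces with loss of Ph3PO. The closest known reaction types are the Mitsunobu cyclisation of 1-(2-hydroxyaryl)-3-hydroxy-2-methylbutan-1-ones to 2,3-dimethylchroman-4-ones and the Mitsunobu O-alkylation of cyclic 1,3-diketone enols. The dihydropyranone ring closes in the 6-exo-tet mode. C8 is set by inversion of the (3S)-carbinol from the Evans aldol (S to R) and C9 is carried over unchanged from the same aldol, so the syn aldol gives the trans 8R,9R ring; trans is also the thermodynamic arrangement, so a small amount of C9 epimer should converge on it with a trace of amine. The step needs alkylation at the C7 oxygen only and substitution in preference to elimination: the δ-lactone has tied up both O1 and the carboxyl group (the two competing pronucleophiles), the C5 oxygen cannot reach the carbinol, and low temperature with slow DIAD addition in a weakly polar solvent should favour SN2 over E1cB loss of the β-oxyphosphonium group.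

Step 19
Reactants: 32
Product: 33 (3S)-3-[(2R,3R,8S)-5-hydroxy-2,3-dimethyl-8-(3-methylbut-2-en-1-yl)-8-[(2R)-5-methyl-2-(prop-1-en-2-yl)hex-4-en-1-yl]-4,7-dioxo-3,4,7,8-tetrahydro-2H-chromen-6-yl]-3-phenylpropanoic acid (target)
Conditions: LiOH, THF/H2O, 0 °C; then 1 M HCl to pH 3
Reagents that add atoms: lithium hydroxide, [Li+].[OH-]
Why: saponification of the enol δ-lactone (an activated ester), which should be much faster than attack on the vinylogous ester of ring C, and the enolate so formed shields ring C from retro-oxa-Michael opening until acidification releases the free acid.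

**Compound list**

1 | (R)-4-benzyl-3-propanoyl-1,3-oxazolidin-2-one | CCC(=O)N1[C@H](Cc2ccccc2)COC1=O | starting material
2 | acetaldehyde | CC=O | starting material
3 | dibutylboron Z-enolate of 1 (formed in the flask) | CCCCB(CCCC)O/C(=C\C)N1[C@H](Cc2ccccc2)COC1=O | intermediate
4 | (4R)-4-benzyl-3-[(2R,3S)-3-hydroxy-2-methylbutanoyl]-1,3-oxazolidin-2-one | C[C@H](O)[C@@H](C)C(=O)N1[C@H](Cc2ccccc2)COC1=O | intermediate
5 | (2R,3S)-3-hydroxy-N-methoxy-N,2-dimethylbutanamide | C[C@H](O)[C@@H](C)C(=O)N(C)OC | intermediate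
6 | (2R,3S)-N-methoxy-3-(methoxymethoxy)-N,2-dimethylbutanamide | C[C@H](OCOC)[C@@H](C)C(=O)N(C)OC | intermediate
7 | phloroglucinol | Oc1cc(O)cc(O)c1 | starting material
8 | 1,3,5-tris(methoxymethoxy)benzene | COCOc1cc(OCOC)cc(OCOC)c1 | intermediate
9 | 2,4,6-tris(methoxymethoxy)phenyllithium (formed in the flask) | [Li]c1c(OCOC)cc(OCOC)cc1OCOC | intermediate
10 | (2R,3S)-3-(methoxymethoxy)-2-methyl-1-[2,4,6-tris(methoxymethoxy)phenyl]butan-1-one | C[C@H](OCOC)[C@@H](C)C(=O)c1c(OCOC)cc(OCOC)cc1OCOC | intermediate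
11 | (2R,3S)-1-[2-hydroxy-4,6-bis(methoxymethoxy)phenyl]-3-(methoxymethoxy)-2-methylbutan-1-one | C[C@H](OCOC)[C@@H](C)C(=O)c1c(O)cc(OCOC)cc1OCOC | intermediate
12 | propiolic acid | C#CC(=O)O | starting material
13 | 3,5-bis(methoxymethoxy)-2-[(2R,3S)-3-(methoxymethoxy)-2-methylbutanoyl]phenyl prop-2-ynoate | C[C@H](OCOC)[C@@H](C)C(=O)c1c(OC(=O)C#C)cc(OCOC)cc1OCOC | intermediate
14 | 5,7-bis(methoxymethoxy)-8-[(2R,3S)-3-(methoxymethoxy)-2-methylbutanoyl]-2H-chromen-2-one | C[C@H](OCOC)[C@@H](C)C(=O)c1c(OCOC)cc(OCOC)c2ccc(=O)oc12 | intermediate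
15 | phenylboronic acid | OB(O)c1ccccc1 | starting material
16 | (4S)-5,7-bis(methoxymethoxy)-8-[(2R,3S)-3-(methoxymethoxy)-2-methylbutanoyl]-4-phenylchroman-2-one | C[C@H](OCOC)[C@@H](C)C(=O)c1c(OCOC)cc(OCOC)c2c1OC(=O)C[C@H]2c1ccccc1 | intermediate
17 | (4S)-6-iodo-5,7-bis(methoxymethoxy)-8-[(2R,3S)-3-(methoxymethoxy)-2-methylbutanoyl]-4-phenylchroman-2-one | C[C@H](OCOC)[C@@H](C)C(=O)c1c(OCOC)c(I)c(OCOC)c2c1OC(=O)C[C@H]2c1ccccc1 | intermediate
18 | (S)-4-benzyl-1,3-oxazolidin-2-one | O=C1N[C@@H](Cc2ccccc2)CO1 | starting material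
19 | 3-methylbut-2-enoyl chloride | CC(C)=CC(=O)Cl | starting material
20 | lithium (S)-4-benzyl-2-oxo-1,3-oxazolidin-3-ide (formed in the flask) | [Li]N1[C@@H](Cc2ccccc2)COC1=O | intermediate
21 | (4S)-4-benzyl-3-(3-methylbut-2-enoyl)-1,3-oxazolidin-2-one | CC(C)=CC(=O)N1[C@@H](Cc2ccccc2)COC1=O | intermediate
22 | 1-bromo-3-methylbut-2-ene (prenyl bromide) | CC(C)=CCBr | starting material
23 | sodium Z-dienolate of 21 (formed in the flask) | C=C(C)/C=C(\[O-])N1[C@@H](Cc2ccccc2)COC1=O.[Na+] | intermediate
24 | (4S)-4-benzyl-3-[(2S)-5-methyl-2-(prop-1-en-2-yl)hex-4-enoyl]-1,3-oxazolidin-2-one | C=C(C)[C@H](CC=C(C)C)C(=O)N1[C@@H](Cc2ccccc2)COC1=O | intermediate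
25 | (S)-lavandulol, (2S)-5-methyl-2-(prop-1-en-2-yl)hex-4-en-1-ol | C=C(C)[C@H](CC=C(C)C)CO | intermediate
26 | (S)-lavandulyl iodide, (3S)-3-(iodomethyl)-2,6-dimethylhepta-1,5-diene | C=C(C)[C@H](CC=C(C)C)CI | intermediate
27 | (S)-lavandulylzinc iodide (formed in the flask) | C=C(C)[C@H](CC=C(C)C)C[Zn]I | intermediate
28 | (4S)-5,7-bis(methoxymethoxy)-8-[(2R,3S)-3-(methoxymethoxy)-2-methylbutanoyl]-6-[(2R)-5-methyl-2-(prop-1-en-2-yl)hex-4-en-1-yl]-4-phenylchroman-2-one | C[C@H](OCOC)[C@@H](C)C(=O)c1c(OCOC)c(C[C@@H](CC=C(C)C)C(C)=C)c(OCOC)c2c1OC(=O)C[C@H]2c1ccccc1 | intermediate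
29 | (4S)-5,7-dihydroxy-8-[(2R,3S)-3-hydroxy-2-methylbutanoyl]-6-[(2R)-5-methyl-2-(prop-1-en-2-yl)hex-4-en-1-yl]-4-phenylchroman-2-one | C[C@H](O)[C@@H](C)C(=O)c1c(O)c(C[C@@H](CC=C(C)C)C(C)=C)c(O)c2c1OC(=O)C[C@H]2c1ccccc1 | intermediate
30 | 3-methylbut-2-en-1-yl acetate (prenyl acetate) | CC(C)=CCOC(C)=O | starting material
31 | (4S,6S)-7-hydroxy-8-[(2R,3S)-3-hydroxy-2-methylbutanoyl]-6-(3-methylbut-2-en-1-yl)-6-[(2R)-5-methyl-2-(prop-1-en-2-yl)hex-4-en-1-yl]-4-phenyl-3,4-dihydro-2H-chromene-2,5(6H)-dione | C=C(C)[C@H](CC=C(C)C)C[C@]1(CC=C(C)C)C(=O)C2=C(OC(=O)C[C@H]2c2ccccc2)C(C(=O)[C@H](C)[C@H](C)O)=C1O | intermediate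
32 | (4S,6S,8R,9R)-8,9-dimethyl-6-(3-methylbut-2-en-1-yl)-6-[(2R)-5-methyl-2-(prop-1-en-2-yl)hex-4-en-1-yl]-4-phenyl-3,4,8,9-tetrahydro-2H-pyrano[2,3-f]chromene-2,5,10(6H)-trione | C=C(C)[C@H](CC=C(C)C)C[C@]1(CC=C(C)C)C(=O)C2=C(OC(=O)C[C@H]2c2ccccc2)C2=C1O[C@H](C)[C@@H](C)C2=O | intermediate
33 | (3S)-3-[(2R,3R,8S)-5-hydroxy-2,3-dimethyl-8-(3-methylbut-2-en-1-yl)-8-[(2R)-5-methyl-2-(prop-1-en-2-yl)hex-4-en-1-yl]-4,7-dioxo-3,4,7,8-tetrahydro-2H-chromen-6-yl]-3-phenylpropanoic acid (CNP0150579.1) | C=C(C)[C@H](CC=C(C)C)C[C@]1(CC=C(C)C)C(=O)C([C@@H](CC(=O)O)c2ccccc2)=C(O)C2=C1O[C@H](C)[C@@H](C)C2=O | target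

**Step count and risks**

Total step count: 19. Longest linear sequence: 14 steps (steps 1–3, 5–10 and 15–19).

Steps most likely to fail:

1. Step 17 (proposed new method). The catalyst may discriminate poorly between the two faces of C6, whose two substituents differ only beyond their first CH2 group; O-prenylation or attack at the substituted allyl terminus may also compete. Fallback with known chemistry: starting from 29, the classical base-mediated dearomative C-alkylation of an acylphloroglucinol phenoxide with prenyl bromide 22 (DBU, toluene, 0 °C) would give 31 together with its C6 epimer, (4S,6R)-7-hydroxy-8-[(2R,3S)-3-hydroxy-2-methylbutanoyl]-6-(3-methylbut-2-en-1-yl)-6-[(2R)-5-methyl-2-(prop-1-en-2-yl)hex-4-en-1-yl]-4-phenyl-3,4-dihydro-2H-chromene-2,5(6H)-dione F1. The two diastereomers would be separated by chromatography and the route rejoined at 31.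

2. Step 18 (key step). The activated hydroxyl may be lost by β-elimination toward the enone, or the ring may close front-side through an enol-oxyphosphonium species; either process erodes the configuration at C8. Fallback: starting from 31, the alcohol would be eliminated on purpose (PPh3/DIAD then Et3N, or MsCl/Et3N) to the enone (4S,6S)-7-hydroxy-8-[(2E)-2-methylbut-2-enoyl]-6-(3-methylbut-2-en-1-yl)-6-[(2R)-5-methyl-2-(prop-1-en-2-yl)hex-4-en-1-yl]-4-phenyl-3,4-dihydro-2H-chromene-2,5(6H)-dione F2. Ring C would then be closed by a cinchona-alkaloid-catalysed intramolecular oxa-Michael addition (quinine or quinidine, chosen for the 8R sense), a reaction type known for 2-hydroxyaryl 2-methylbut-2-enoyl ketones. Amine-promoted equilibration at C9 to the trans isomer would follow, and the route would be rejoined at 32.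

3. Step 9. Aryl transfer to C4 may be slow or poorly face-selective because the peri 5-OMOM group crowds that carbon, leaving protodeboronation to win. Fallback: starting from 11, Steglich esterification with 3-phenylpropiolic acid would give 3,5-bis(methoxymethoxy)-2-[(2R,3S)-3-(methoxymethoxy)-2-methylbutanoyl]phenyl 3-phenylprop-2-ynoate F3. Gold-catalysed hydroarylation (Ph3PAuCl, AgOTf) would give 5,7-bis(methoxymethoxy)-8-[(2R,3S)-3-(methoxymethoxy)-2-methylbutanoyl]-4-phenyl-2H-chromen-2-one F4. A copper-hydride-catalysed asymmetric conjugate reduction (Cu(OAc)2, the DTBM-SEGPHOS antipode that gives 4S, diethoxymethylsilane, t-BuOH) would then set the benzylic centre by hydride delivery instead of aryl delivery, and the route would be rejoined at 16.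

Further compounds
F1 | step 17 | (4S,6R)-7-hydroxy-8-[(2R,3S)-3-hydroxy-2-methylbutanoyl]-6-(3-methylbut-2-en-1-yl)-6-[(2R)-5-methyl-2-(prop-1-en-2-yl)hex-4-en-1-yl]-4-phenyl-3,4-dihydro-2H-chromene-2,5(6H)-dione | C=C(C)[C@H](CC=C(C)C)C[C@@]1(CC=C(C)C)C(=O)C2=C(OC(=O)C[C@H]2c2ccccc2)C(C(=O)[C@H](C)[C@H](C)O)=C1O
F2 | step 18 | (4S,6S)-7-hydroxy-8-[(2E)-2-methylbut-2-enoyl]-6-(3-methylbut-2-en-1-yl)-6-[(2R)-5-methyl-2-(prop-1-en-2-yl)hex-4-en-1-yl]-4-phenyl-3,4-dihydro-2H-chromene-2,5(6H)-dione | C=C(C)[C@H](CC=C(C)C)C[C@]1(CC=C(C)C)C(=O)C2=C(OC(=O)C[C@H]2c2ccccc2)C(C(=O)/C(C)=C/C)=C1O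
F3 | step 9 | 3,5-bis(methoxymethoxy)-2-[(2R,3S)-3-(methoxymethoxy)-2-methylbutanoyl]phenyl 3-phenylprop-2-ynoate | C[C@H](OCOC)[C@@H](C)C(=O)c1c(OC(=O)C#Cc2ccccc2)cc(OCOC)cc1OCOC
F4 | step 9 | 5,7-bis(methoxymethoxy)-8-[(2R,3S)-3-(methoxymethoxy)-2-methylbutanoyl]-4-phenyl-2H-chromen-2-one | C[C@H](OCOC)[C@@H](C)C(=O)c1c(OCOC)cc(OCOC)c2c(-c3ccccc3)cc(=O)oc12
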